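Ring A is cut between C1 and C6: its gem-dimethyl C1, the C4=C5 alkene, the stereocentre C6 and the C3 oxygen map onto an open-chain enone. The precursor is 5-oxogeranyl acetate, in which the C1=C2–C3=O enone faces the isolated C5=C6 alkene and C7 carries an acetate. A confined chiral Brønsted acid turns the enone into an electrophile at C1; attack by C6 closes ring A, sets C6 (6R) and, after loss of H4, leaves a conjugated C3 ketone. Reduction then fixes C3 (3S), and a Julia–Kocienski olefination at C7=C8 joins the ring to purchased crocetin dialdehyde.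

Key step: step 5

Remark: carotenoid numbering is used (ring A: C1 gem-dimethyl, C2, C3–O, C4=C5, C6; chain from C7; primed numbers from the aldehyde end); the target is (3S,6R), with the C3 hydroxyl and the C6 chain cis.
Remark: an acetate would not survive a lithiated dithiane, so the C7 oxygen passes through the alkylation as a lithium alkoxide and is acetylated in the same flask.
Remark: crocetin dialdehyde (C20) is taken as a purchased building block, used in excess and recovered.

Step 1
Reactants: 1 3-methylbut-2-enal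
Product: 2 2-(2-methylprop-1-en-1-yl)-1,3-dithiane
Conditions: HS(CH2)3SH, BF3·OEt2 (cat.), CH2Cl2, −20 °C to 0 °C
Reagents that add atoms: propane-1,3-dithiol, SCCCS
Why: Lewis-acid-catalysed dithioacetalisation (the masking half of a Corey–Seebach umpolung) should give the 1,2-adduct, because conjugate thiol addition is slowed by the doubly methylated alkene terminus.

Step 2
Reactants: 3 (2E)-4-chloro-3-methylbut-2-en-1-yl acetate
Product: 4 (2E)-4-chloro-3-methylbut-2-en-1-ol
Conditions: K2CO3 (0.1 equiv), MeOH, 0 °C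
Reagents that add atoms: none
Why: Carbonate-catalysed transesterification (methanolysis) of the primary acetate is fast at 0 °C, where the allylic chloride is not yet displaced and the E alkene is not touched.

Step 3
Reactants: 2 2-(2-methylprop-1-en-1-yl)-1,3-dithiane; 4 (2E)-4-chloro-3-methylbut-2-en-1-ol
Product: 8 (2E)-3-methyl-4-[2-(2-methylprop-1-en-1-yl)-1,3-dithian-2-yl]but-2-en-1-yl acetate, via lithiated dithiane 5 (not isolated), via lithium chloroalkoxide 6 (not isolated), via lithium alkoxide 7 (not isolated)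
Conditions: 2, n-BuLi, THF, −78 to −25 °C; 4, n-BuLi, THF, −78 °C (second flask); combine, −78 to −20 °C; then Ac2O, −20 °C to rt
Reagents that add atoms: acetic anhydride, CC(=O)OC(C)=O
Why: Corey–Seebach alkylation: the sulfur-stabilised anion 5 should react at its dithiane carbon (the other terminus is a hindered CMe2 carbon) by SN2 at the primary allylic chloride with the E alkene retained, the C7 oxygen being masked as alkoxide 6 so that no ester meets the carbanion, and alkoxide 7 is then acetylated in the same flask.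

Step 4
Reactants: 8 (2E)-3-methyl-4-[2-(2-methylprop-1-en-1-yl)-1,3-dithian-2-yl]but-2-en-1-yl acetate
Product: 9 (2E)-3,7-dimethyl-5-oxoocta-2,6-dien-1-yl acetate (5-oxogeranyl acetate)
Conditions: MeI, CaCO3, MeCN–H2O (4:1), 40 °C
Reagents that add atoms: water, O
Why: Alkylative dithiane hydrolysis (S-methylation, ring opening to a thionium ion, hydration) releases the ketone under neutral, carbonate-buffered conditions, which should keep the C5=C6 alkene out of conjugation and the base-sensitive acetate in place.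

Step 5
Reactants: 9 (2E)-3,7-dimethyl-5-oxoocta-2,6-dien-1-yl acetate
Product: 11 [(1R)-2,6,6-trimethyl-4-oxocyclohex-2-en-1-yl]methyl acetate, via ring A dienol 10 (not isolated)
Conditions: chiral imidodiphosphorimidate Brønsted acid (5 mol%; the antipode that gives the R ketone 11; P–N–P core carrying two 3,3'-bis[3,5-bis(trifluoromethyl)phenyl]-1,1'-binaphthalene-2,2'-diyl units, both phosphorus atoms as P=N–SO2CF3), CHCl3, −40 °C; cold filtration through silica
Reagents that add atoms: none
Why: Proposed new method: the confined acid protonates the C3 carbonyl of 9, C6 of the trisubstituted C5=C6 alkene adds to the dimethyl-substituted terminus C1 of the resulting hydroxyallyl cation (Markovnikov, tertiary cation at C5), and loss of H4, the proton lying between that cation and the enol, gives dienol 10, which tautomerises to ketone 11 with the alkene held at C4=C5; the closest known reaction types are the proton-induced ring closure of geranyl acetate to α-cyclogeranyl acetate, Lewis-acid-triggered additions of alkenes to enone β-carbons, and Nazarov and carbonyl–ene ring closures run under chiral imidodiphosphorimidate acids. Ring A closes in a 6-endo-trig mode, with both the enone C1=C2 bond and the attacking C5=C6 bond inside the new ring. The single new stereocentre C6 (1R in 11) is controlled by the chiral counter-anion, which holds the hydroxyallyl cation by a hydrogen bond in its pocket and leaves one face of the C5=C6 alkene open to C1; which catalyst antipode gives 6R must be fixed once by correlation. The step needs ring closure to outrun acid-catalysed migration of the C5=C6 alkene into conjugation (which would open a Nazarov path) and needs the product to escape γ-enolisation at C6; the placement of the nucleophilic trisubstituted alkene opposite C1, the deactivated and non-ionising C7 acetate, the low temperature and the low acid loading should secure this.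

Step 6
Reactants: 11 [(1R)-2,6,6-trimethyl-4-oxocyclohex-2-en-1-yl]methyl acetate
Product: 12 [(1R,4S)-4-hydroxy-2,6,6-trimethylcyclohex-2-en-1-yl]methyl acetate
Conditions: (R)-2-methyl-CBS-oxazaborolidine [(R)-1-methyl-3,3-diphenyltetrahydro-1H,3H-pyrrolo[1,2-c][1,3,2]oxazaborole] (20 mol%), catecholborane, toluene, −78 °C
Reagents that add atoms: none
Why: Corey–Bakshi–Shibata reduction: the oxazaborolidine–borane complex should bind the carbonyl oxygen on the side away from the larger alkenyl flank (C4=C5) and deliver hydride in 1,2-fashion to the face that makes C3 S (hydroxyl cis to the C6 side chain), while the non-basic medium spares the γ-proton at C6 and the acetate.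

Step 7
Reactants: 12 [(1R,4S)-4-hydroxy-2,6,6-trimethylcyclohex-2-en-1-yl]methyl acetate
Product: 13 [(1R,4S)-4-{[tert-butyl(dimethyl)silyl]oxy}-2,6,6-trimethylcyclohex-2-en-1-yl]methyl acetate
Conditions: TBSCl, imidazole, DMF, rt
Reagents that add atoms: tert-butyldimethylsilyl chloride, CC(C)(C)[Si](C)(C)Cl
Why: Standard silylation of a secondary allylic alcohol with a silyl chloride and imidazole, in which no stereocentre is touched.

Step 8
Reactants: 13 [(1R,4S)-4-{[tert-butyl(dimethyl)silyl]oxy}-2,6,6-trimethylcyclohex-2-en-1-yl]methyl acetate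
Product: 14 [(1R,4S)-4-{[tert-butyl(dimethyl)silyl]oxy}-2,6,6-trimethylcyclohex-2-en-1-yl]methanol
Conditions: K2CO3, MeOH, rt
Reagents that add atoms: none
Why: Base-catalysed methanolysis of the primary acetate; with the ketone gone C6 carries no acidic proton, and the silyl ether is stable to carbonate.

Step 9
Reactants: 14 [(1R,4S)-4-{[tert-butyl(dimethyl)silyl]oxy}-2,6,6-trimethylcyclohex-2-en-1-yl]methanol
Product: 15 5-({[(1R,4S)-4-{[tert-butyl(dimethyl)silyl]oxy}-2,6,6-trimethylcyclohex-2-en-1-yl]methyl}sulfanyl)-1-phenyl-1H-tetrazole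
Conditions: PPh3, DIAD, THF, 0 °C to rt
Reagents that add atoms: 1-phenyl-1H-tetrazole-5-thiol, Sc1nnnn1-c1ccccc1
Why: Mitsunobu thioetherification: the acidic tetrazole thiol displaces the activated primary hydroxyl at C7 by SN2 at a carbon that is not stereogenic, so C3 and C6 are unaffected.

Step 10
Reactants: 15 5-({[(1R,4S)-4-{[tert-butyl(dimethyl)silyl]oxy}-2,6,6-trimethylcyclohex-2-en-1-yl]methyl}sulfanyl)-1-phenyl-1H-tetrazole
Product: 16 5-({[(1R,4S)-4-{[tert-butyl(dimethyl)silyl]oxy}-2,6,6-trimethylcyclohex-2-en-1-yl]methyl}sulfonyl)-1-phenyl-1H-tetrazole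
Conditions: (NH4)6Mo7O24·4H2O (10 mol%), 30% aq. H2O2, EtOH, 0 °C to rt
Reagents that add atoms: hydrogen peroxide, OO
Why: Molybdate-catalysed peroxide oxidation should take the sulfide to the sulfone far faster than it epoxidises the trisubstituted ring alkene, whose allylic oxygen is silylated and cannot direct the oxidant.

Step 11
Reactants: 16 5-({[(1R,4S)-4-{[tert-butyl(dimethyl)silyl]oxy}-2,6,6-trimethylcyclohex-2-en-1-yl]methyl}sulfonyl)-1-phenyl-1H-tetrazole; 17 crocetin dialdehyde, (2E,4E,6E,8E,10E,12E,14E)-2,6,11,15-tetramethylhexadeca-2,4,6,8,10,12,14-heptaenedial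
Product: 19 (2E,4E,6E,8E,10E,12E,14E,16E)-17-[(1R,4S)-4-{[tert-butyl(dimethyl)silyl]oxy}-2,6,6-trimethylcyclohex-2-en-1-yl]-2,6,11,15-tetramethylheptadeca-2,4,6,8,10,12,14,16-octaenal, via potassium sulfonyl carbanion 18 (not isolated)
Conditions: KN(SiMe3)2, DME, −60 °C; then 17 (2.5 equiv) in THF, −60 °C to rt, argon, dim light
Reagents that add atoms: none
Why: Julia–Kocienski olefination: carbanion 18 adds to one aldehyde group of the symmetric dialdehyde, and Smiles rearrangement with loss of SO2 and tetrazolyloxide should give the C7=C8 alkene as the E isomer (potassium counter-ion, ether solvent, bulky C6 substituent), while the excess of 17 limits reaction at both ends and C6, which is not acidic, keeps its configuration.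

Step 12
Reactants: 19 (2E,4E,6E,8E,10E,12E,14E,16E)-17-[(1R,4S)-4-{[tert-butyl(dimethyl)silyl]oxy}-2,6,6-trimethylcyclohex-2-en-1-yl]-2,6,11,15-tetramethylheptadeca-2,4,6,8,10,12,14,16-octaenal
Product: 20 (2E,4E,6E,8E,10E,12E,14E,16E)-17-[(1R,4S)-4-hydroxy-2,6,6-trimethylcyclohex-2-en-1-yl]-2,6,11,15-tetramethylheptadeca-2,4,6,8,10,12,14,16-octaenal
Conditions: Bu4NF, AcOH (1:1), THF, 0 °C to rt, argon, dim light
Reagents that add atoms: none
Why: Fluoride-mediated desilylation; buffering with acetic acid keeps the medium near neutral, so that neither the polyenal (base) nor the allylic C3–O bond (acid) is put at risk and C3 keeps its configuration.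

Compound list
1 | 3-methylbut-2-enal | CC(C)=CC=O | starting material
2 | 2-(2-methylprop-1-en-1-yl)-1,3-dithiane | CC(C)=CC1SCCCS1 | intermediate
3 | (2E)-4-chloro-3-methylbut-2-en-1-yl acetate | CC(=O)OC/C=C(\C)CCl | starting material
4 | (2E)-4-chloro-3-methylbut-2-en-1-ol | OC/C=C(\C)CCl | intermediate
5 | 2-lithio-2-(2-methylprop-1-en-1-yl)-1,3-dithiane (not isolated) | [Li]C1(C=C(C)C)SCCCS1 | intermediate
6 | lithium (2E)-4-chloro-3-methylbut-2-en-1-olate (not isolated) | [Li+].[O-]C/C=C(\C)CCl | intermediate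
7 | lithium (2E)-3-methyl-4-[2-(2-methylprop-1-en-1-yl)-1,3-dithian-2-yl]but-2-en-1-olate (not isolated) | [Li+].[O-]C/C=C(\C)CC1(C=C(C)C)SCCCS1 | intermediate
8 | (2E)-3-methyl-4-[2-(2-methylprop-1-en-1-yl)-1,3-dithian-2-yl]but-2-en-1-yl acetate | CC(=O)OC/C=C(\C)CC1(C=C(C)C)SCCCS1 | intermediate
9 | (2E)-3,7-dimethyl-5-oxoocta-2,6-dien-1-yl acetate (5-oxogeranyl acetate, key-step precursor) | CC(C)=CC(=O)C/C(C)=C/COC(C)=O | intermediate
10 | [(1S)-4-hydroxy-2,6,6-trimethylcyclohexa-2,4-dien-1-yl]methyl acetate (not isolated; same spatial arrangement at the ring CH as in 11, the letter changes only through the priority rules) | CC1=CC(O)=CC(C)(C)[C@H]1COC(C)=O | intermediate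
11 | [(1R)-2,6,6-trimethyl-4-oxocyclohex-2-en-1-yl]methyl acetate (key-step product) | CC1=CC(=O)CC(C)(C)[C@H]1COC(C)=O | intermediate
12 | [(1R,4S)-4-hydroxy-2,6,6-trimethylcyclohex-2-en-1-yl]methyl acetate | CC1=C[C@@H](O)CC(C)(C)[C@H]1COC(C)=O | intermediate
13 | [(1R,4S)-4-{[tert-butyl(dimethyl)silyl]oxy}-2,6,6-trimethylcyclohex-2-en-1-yl]methyl acetate | CC1=C[C@@H](O[Si](C)(C)C(C)(C)C)CC(C)(C)[C@H]1COC(C)=O | intermediate
14 | [(1R,4S)-4-{[tert-butyl(dimethyl)silyl]oxy}-2,6,6-trimethylcyclohex-2-en-1-yl]methanol | CC1=C[C@@H](O[Si](C)(C)C(C)(C)C)CC(C)(C)[C@H]1CO | intermediate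
15 | 5-({[(1R,4S)-4-{[tert-butyl(dimethyl)silyl]oxy}-2,6,6-trimethylcyclohex-2-en-1-yl]methyl}sulfanyl)-1-phenyl-1H-tetrazole | CC1=C[C@@H](O[Si](C)(C)C(C)(C)C)CC(C)(C)[C@H]1CSc1nnnn1-c1ccccc1 | intermediate
16 | 5-({[(1R,4S)-4-{[tert-butyl(dimethyl)silyl]oxy}-2,6,6-trimethylcyclohex-2-en-1-yl]methyl}sulfonyl)-1-phenyl-1H-tetrazole | CC1=C[C@@H](O[Si](C)(C)C(C)(C)C)CC(C)(C)[C@H]1CS(=O)(=O)c1nnnn1-c1ccccc1 | intermediate
17 | crocetin dialdehyde, (2E,4E,6E,8E,10E,12E,14E)-2,6,11,15-tetramethylhexadeca-2,4,6,8,10,12,14-heptaenedial | O=C/C(C)=C/C=C/C(C)=C/C=C/C=C(C)/C=C/C=C(\C)C=O | starting material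
18 | potassium salt of the C7 carbanion of sulfone 16 (not isolated) | [K+].CC1=C[C@@H](O[Si](C)(C)C(C)(C)C)CC(C)(C)[C@H]1[CH-]S(=O)(=O)c1nnnn1-c1ccccc1 | intermediate
19 | (2E,4E,6E,8E,10E,12E,14E,16E)-17-[(1R,4S)-4-{[tert-butyl(dimethyl)silyl]oxy}-2,6,6-trimethylcyclohex-2-en-1-yl]-2,6,11,15-tetramethylheptadeca-2,4,6,8,10,12,14,16-octaenal | CC1=C[C@@H](O[Si](C)(C)C(C)(C)C)CC(C)(C)[C@H]1/C=C/C(C)=C/C=C/C(C)=C/C=C/C=C(C)/C=C/C=C(\C)C=O | intermediate
20 | (2E,4E,6E,8E,10E,12E,14E,16E)-17-[(1R,4S)-4-hydroxy-2,6,6-trimethylcyclohex-2-en-1-yl]-2,6,11,15-tetramethylheptadeca-2,4,6,8,10,12,14,16-octaenal, (3S,6R)-3-hydroxy-8'-apo-ε-caroten-8'-al | CC1=C[C@@H](O)CC(C)(C)[C@H]1/C=C/C(C)=C/C=C/C(C)=C/C=C/C=C(C)/C=C/C=C(\C)C=O | target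

Total step count: 12.
Longest linear sequence: 11 steps (steps 1, 3 to 12 from compound 1; equally steps 2 to 12 from compound 3).

Steps most likely to fail

1. Step 5 (Proposed new method). The C5=C6 alkene may slip into conjugation before the ring closes and the resulting cross-conjugated ketone may then close by a Nazarov path. The ion pair may also discriminate the two alkene faces poorly, or the product may enolise towards C6 and lose acetate. Fallback, all known chemistry: it does not start from a numbered compound; purchased geranyl acetate F1 takes the place of 9 (steps 1 to 4 are then not needed), and the fallback comes back to the route at 11. Proton-induced cyclisation of geranyl acetate F1 (ClSO3H, 2-nitropropane, −78 °C) would give racemic α-cyclogeranyl acetate F2. Allylic oxidation of its C3 methylene (CrO3, 3,5-dimethylpyrazole, CH2Cl2, −20 °C) would give racemic keto acetate F3. Preparative chromatography on a cellulose tris(3,5-dimethylphenylcarbamate) phase would then deliver the 6R enantiomer 11.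

2. Step 6. Facial selectivity may be poor, because the two flanks of the carbonyl differ little in size and the ring's own bias (the axial methyl at C1) may oppose the catalyst. Fallback: it sets out from 11 and comes back at 12. Luche reduction (NaBH4, CeCl3·7H2O, MeOH, −78 °C) would give both C3 epimers without reagent control. Chromatography would separate 12 from the 3R epimer F4. The 3R epimer F4 would be returned to 11 with MnO2 (CH2Cl2, rt) and reduced again.

3. Step 11. E selectivity may erode with the conjugated aldehyde, the hindered sulfonyl carbanion may add sluggishly, and both aldehyde groups of 17 may react. Fallback with the polarity at C7 reversed and the chain built in three blocks: it sets out from 14 and comes back at 19.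
- Oxidation of 14 (Dess–Martin periodinane, NaHCO3, CH2Cl2, 0 °C) would give aldehyde F5, which is used at once.
- Takai iodo-olefination (CrCl2, CHI3, THF, 0 °C) would give E vinyl iodide F6.
- Stille coupling (Pd2(dba)3, AsPh3, NMP, rt) with (E)-3-(tributylstannyl)but-2-en-1-ol F7 (made from but-2-yn-1-ol by stannylcupration) would give dienol F8.
- PPh3·HBr (MeOH–CH2Cl2, 0 °C) would give phosphonium bromide F9.
- Wittig reaction with an excess of purchased (2E,4E,6E)-2,7-dimethylocta-2,4,6-trienedial (NaOMe, CH2Cl2–MeOH, then thermal equilibration of any 11Z isomer) would give C25 aldehyde F10.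
- Horner–Wadsworth–Emmons reaction with ethyl (2E)-4-(diethoxyphosphoryl)-2-methylbut-2-enoate (NaN(SiMe3)2, THF, −78 to 0 °C) would give C30 ester F11.
- i-Bu2AlH (CH2Cl2, −78 °C) would give C30 alcohol F12, and MnO2 (CH2Cl2, rt) would return 19.

Further compounds
F1 | step 5 | geranyl acetate, (2E)-3,7-dimethylocta-2,6-dien-1-yl acetate (purchased) | CC(C)=CCC/C(C)=C/COC(C)=O
F2 | step 5 | racemic α-cyclogeranyl acetate, (2,6,6-trimethylcyclohex-2-en-1-yl)methyl acetate | CC1=CCCC(C)(C)C1COC(C)=O
F3 | step 5 | racemic (2,6,6-trimethyl-4-oxocyclohex-2-en-1-yl)methyl acetate | CC1=CC(=O)CC(C)(C)C1COC(C)=O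
F4 | step 6 | [(1R,4R)-4-hydroxy-2,6,6-trimethylcyclohex-2-en-1-yl]methyl acetate (3R epimer of 12) | CC1=C[C@H](O)CC(C)(C)[C@H]1COC(C)=O
F5 | step 11 | (1R,4S)-4-{[tert-butyl(dimethyl)silyl]oxy}-2,6,6-trimethylcyclohex-2-ene-1-carbaldehyde | CC1=C[C@@H](O[Si](C)(C)C(C)(C)C)CC(C)(C)[C@H]1C=O
F6 | step 11 | tert-butyl({(1S,4R)-4-[(E)-2-iodoethenyl]-3,5,5-trimethylcyclohex-2-en-1-yl}oxy)dimethylsilane (3S,6R in carotenoid numbering) | CC1=C[C@@H](O[Si](C)(C)C(C)(C)C)CC(C)(C)[C@H]1/C=C/I
F7 | step 11 | (2E)-3-(tributylstannyl)but-2-en-1-ol | CCCC[Sn](CCCC)(CCCC)/C(C)=C/CO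
F8 | step 11 | (2E,4E)-5-[(1R,4S)-4-{[tert-butyl(dimethyl)silyl]oxy}-2,6,6-trimethylcyclohex-2-en-1-yl]-3-methylpenta-2,4-dien-1-ol | CC1=C[C@@H](O[Si](C)(C)C(C)(C)C)CC(C)(C)[C@H]1/C=C/C(C)=C/CO
F9 | step 11 | {(2E,4E)-5-[(1R,4S)-4-{[tert-butyl(dimethyl)silyl]oxy}-2,6,6-trimethylcyclohex-2-en-1-yl]-3-methylpenta-2,4-dien-1-yl}triphenylphosphonium bromide | [Br-].CC1=C[C@@H](O[Si](C)(C)C(C)(C)C)CC(C)(C)[C@H]1/C=C/C(C)=C/C[P+](c1ccccc1)(c1ccccc1)c1ccccc1
F10 | step 11 | (2E,4E,6E,8E,10E,12E)-13-[(1R,4S)-4-{[tert-butyl(dimethyl)silyl]oxy}-2,6,6-trimethylcyclohex-2-en-1-yl]-2,7,11-trimethyltrideca-2,4,6,8,10,12-hexaenal | CC1=C[C@@H](O[Si](C)(C)C(C)(C)C)CC(C)(C)[C@H]1/C=C/C(C)=C/C=C/C(C)=C/C=C/C=C(\C)C=O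
F11 | step 11 | ethyl (2E,4E,6E,8E,10E,12E,14E,16E)-17-[(1R,4S)-4-{[tert-butyl(dimethyl)silyl]oxy}-2,6,6-trimethylcyclohex-2-en-1-yl]-2,6,11,15-tetramethylheptadeca-2,4,6,8,10,12,14,16-octaenoate | CC1=C[C@@H](O[Si](C)(C)C(C)(C)C)CC(C)(C)[C@H]1/C=C/C(C)=C/C=C/C(C)=C/C=C/C=C(C)/C=C/C=C(\C)C(=O)OCC
F12 | step 11 | (2E,4E,6E,8E,10E,12E,14E,16E)-17-[(1R,4S)-4-{[tert-butyl(dimethyl)silyl]oxy}-2,6,6-trimethylcyclohex-2-en-1-yl]-2,6,11,15-tetramethylheptadeca-2,4,6,8,10,12,14,16-octaen-1-ol | CC1=C[C@@H](O[Si](C)(C)C(C)(C)C)CC(C)(C)[C@H]1/C=C/C(C)=C/C=C/C(C)=C/C=C/C=C(C)/C=C/C=C(\C)CO
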